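The numbers in the tables stem from a simulated flask with made-up constants; the scatter is artificial.

0.108 min: that was how long one charged catalyst took, on average, to make one left-handed product in the midnight run. I called this the mean turnover time (inverse of the turnover frequency): catalyst charged times elapsed time, over product made. It replaces the curve by its chord, and the first midnight reading gave 0.0994 min, a gap that a scatter of 1 percentage point on 3.4 % easily covers. The dawn run, with less substrate, gave 0.155 min, a reading longer than the midnight one.

common to all: gas 3.6 mM (held); free catalyst 25 µM; added ligand 31 µM
- dawn: left-handed substrate 24 mM; right-handed substrate 24 mM; run made earlier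
- midnight: left-handed substrate 37 mM; right-handed substrate 37 mM; run made earlier
- flask: left-handed substrate 49 mM; right-handed substrate 49 mM

| run | time / min | left-handed product / % | left-handed substrate / % |
|---|---|---|---|
| dawn | 10.0 | 3.8 | 44.7 |
| dawn | 20.0 | 7.4 | 42.0 |
| dawn | 30.0 | 10.6 | 39.1 |
| dawn | 40.0 | 13.1 | 36.3 |
| dawn | 50.0 | 16.8 | 32.0 |
| midnight | 10.0 | 3.4 | 46.2 |
| midnight | 20.0 | 7.0 | 43.8 |
| midnight | 30.0 | 9.4 | 40.0 |
| midnight | 40.0 | 11.8 | 36.7 |
| midnight | 50.0 | 15.7 | 34.8 |

(standard deviation of a reading: 1 percentage point)

- free catalyst is single-handed; left-handed substrate and right-handed substrate are mirror images of each other, charged as a racemate, each of them at the stated concentration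
- the numbers in the tables scatter by 1 percentage point (one standard deviation)
- at the start none of the gas is in solution
- no earlier run changes the charge of free catalyst; that part of a forecast is a guess

- apparent order in free catalyst when 5.0 % of the left-handed substrate and right-handed substrate together are converted (percent change of the rate of making left-handed product for one percent more free catalyst charged)

My ladder for the midnight run had three rungs: the turnover at 0.108 min, the run at 50.0 min, and 159 min, the time the left-handed substrate charge lasts at the mean rate. Because the turnover was far shorter than the run, and the run shorter than that emptying, I read each stretch of curve as a steady round at nearly fixed substrate. Rate is then catalyst over turnover time, which has order 1 in catalyst while the turnover time stays put as catalyst changes. In the midnight run left-handed substrate outnumbered catalyst 1480 to one, but added ligand, at 31 µM, stood beside 25 µM of catalyst, and that was my open doubt. For the flask I committed to 1. The forecast gave 1.3: “The partly saturated substrate dependence suggests moderate binding”.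

The flask gave 1.0.

    free catalyst + left-handed substrate ⇌ catalyst intermediate A (K = 17.0 M⁻¹, k = 64000 M⁻¹ min⁻¹)
    free catalyst + added ligand ⇌ idle complex (K = 28000 M⁻¹, k = 1.00 × 10⁵ M⁻¹ min⁻¹)
    gas ⇌ reagent, rate k3*(csat - [reagent]) (kL = 33.0 min⁻¹)
    free catalyst + right-handed substrate ⇌ catalyst intermediate B (K = 45.0 M⁻¹, k = 21000 M⁻¹ min⁻¹)
    reagent + catalyst intermediate B → free catalyst + right-handed product (k = 6000 M⁻¹ min⁻¹)
    reagent + catalyst intermediate A → free catalyst + left-handed product (k = 17000 M⁻¹ min⁻¹)

At 0.150 h the catalyst in the flask stood spread over its forms, with free catalyst 22.0 %, catalyst intermediate A 17.2 %, catalyst intermediate B 44.3 % and idle complex 16.5 %, while added ligand kept 86.7 % of its own charge. By 1.50 h in the flask, with reagent then at 3.59 mM, both rounds had run on, idle complex had risen to 21.0 %, added ligand stood at 83.1 %, and left-handed product had reached 21.8 %, a mean turnover time of 0.105 min.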